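The cyclohexenone is disconnected at C2=C3. Ring carbon C5, the only stereocentre, is a tertiary carbinol flanked by three methylene groups (ring C4, ring C6 and side-chain C1'), which is the pattern of a 3-allyl-3-hydroxyglutarate. The allyl group supplies C4 and C3, one acyl arm becomes the vinyl ketone C6–C1(=O)–C2, and the other becomes the C2' ketone bearing the C17 dienyl chain from linoleic acid. Ring-closing metathesis between the allyl and vinyl ketone arms then creates C2=C3 and the six-membered enone in one operation, leaving C5 untouched. Its precursor is an acyclic, O-silylated (S)-carbinol made from an enzymatically desymmetrised glutarate half-ester.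

Key step: step 9

Assumption: pig liver esterase is taken to give the (S)-half-ester 5, by analogy with its behaviour toward 3-hydroxy-3-methylglutarate; should the sense be opposite, the alkaloid route given as fallback for step 2 supplies the same (S)-acid.

Numbering used: ring C1 (C=O), C2=C3, C4, C5 (carbinol), C6; side chain C1' (CH2), C2' (C=O). The target is (5S).

Step 1
Reactants: 1 dimethyl 3-oxopentanedioate; 2 3-bromoprop-1-ene (allyl bromide)
Product: 4 dimethyl 3-hydroxy-3-(prop-2-en-1-yl)pentanedioate (achiral), via allylindium sesquibromide 3 (not isolated)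
Conditions: indium powder (In, 1.0 equiv), 2 (1.5 equiv), THF/H2O 1:1, rt
Reagents that add atoms: none
Why: Barbier-type indium-mediated allylation; the allylindium species formed in the flask is too weakly basic to enolise the β-keto diester in aqueous THF, so it should add to the ketone carbonyl and give the tertiary homoallylic alcohol.

Step 2
Reactants: 4 dimethyl 3-hydroxy-3-(prop-2-en-1-yl)pentanedioate
Product: 5 (3S)-3-hydroxy-3-(2-methoxy-2-oxoethyl)hex-5-enoic acid
Conditions: pig liver esterase, 0.1 M phosphate buffer pH 7.5 (10% DMSO), rt, pH held with 1 M NaOH; then HCl to pH 3, EtOAc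
Reagents that add atoms: water, O
Why: Enzymatic desymmetrisation of a prochiral diester; the esterase should hydrolyse one of the two enantiotopic methoxycarbonylmethyl arms and stop at the half-ester, which sets the carbinol carbon (the future C5) as S by discrimination between the hydroxyl and allyl groups in the active site.

Step 3
Reactants: 5 (3S)-3-hydroxy-3-(2-methoxy-2-oxoethyl)hex-5-enoic acid
Product: 6 methyl (3R)-3-[2-(ethylsulfanyl)-2-oxoethyl]-3-hydroxyhex-5-enoate
Conditions: EtSH, EDC·HCl, DMAP (cat.), CH2Cl2, 0 °C → rt
Reagents that add atoms: ethanethiol, CCS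
Why: Steglich-type carbodiimide thioesterification; the hindered tertiary hydroxyl and the methyl ester should stay untouched, and the descriptor changes to R only because the thioester arm now outranks the ester arm (no bond at the stereocentre is broken).

Step 4
Reactants: 6 methyl (3R)-3-[2-(ethylsulfanyl)-2-oxoethyl]-3-hydroxyhex-5-enoate
Product: 7 methyl (3R)-3-[2-(ethylsulfanyl)-2-oxoethyl]-3-[(triethylsilyl)oxy]hex-5-enoate
Conditions: TESOTf, 2,6-lutidine, CH2Cl2, −78 → 0 °C
Reagents that add atoms: triethylsilyl trifluoromethanesulfonate, CC[Si](CC)(CC)OS(=O)(=O)C(F)(F)F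
Why: Silylation of a hindered tertiary alcohol with a silyl triflate and a non-nucleophilic base; the ether should block retro-aldol cleavage now and oxa-Michael addition later, without affecting the stereocentre.

Step 5
Reactants: 8 linoleic acid, (9Z,12Z)-octadeca-9,12-dienoic acid
Product: 10 (8Z,11Z)-1-iodoheptadeca-8,11-diene, via Barton ester 9 (not isolated)
Conditions: 2-mercaptopyridine N-oxide, DCC, CH2Cl2, 0 °C → rt, dark; filter; then CHI3, cyclohexene, visible light, rt
Reagents that add atoms: iodoform, IC(I)I
Why: Barton decarboxylative iodination; the thiohydroxamate ester should fragment under visible light to the primary C17 radical, which takes iodine from iodoform faster than it can reach the remote skipped diene, while cyclohexene scavenges stray iodine atoms that could isomerise the Z-alkenes.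

Step 6
Reactants: 7 methyl (3R)-3-[2-(ethylsulfanyl)-2-oxoethyl]-3-[(triethylsilyl)oxy]hex-5-enoate; 10 (8Z,11Z)-1-iodoheptadeca-8,11-diene
Product: 12 methyl (3S,13Z,16Z)-5-oxo-3-(prop-2-en-1-yl)-3-[(triethylsilyl)oxy]docosa-13,16-dienoate, via alkylzinc iodide 11 (not isolated)
Conditions: 10, Zn dust (activated with BrCH2CH2Br and Me3SiCl), THF, 40 °C; then 7, PdCl2(PPh3)2 (5 mol %), toluene, rt
Reagents that add atoms: none
Why: Fukuyama coupling; zerovalent palladium should insert into the C–S bond, transmetallation from the alkylzinc iodide and reductive elimination then give the ketone, and the organozinc tolerates the methyl ester, silyl ether and alkenes (the descriptor returns to S by priority change only).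

Step 7
Reactants: 12 methyl (3S,13Z,16Z)-5-oxo-3-(prop-2-en-1-yl)-3-[(triethylsilyl)oxy]docosa-13,16-dienoate
Product: 13 (3S,13Z,16Z)-5-oxo-3-(prop-2-en-1-yl)-3-[(triethylsilyl)oxy]docosa-13,16-dienoic acid
Conditions: Me3SnOH, ClCH2CH2Cl, 70 °C; then cold 0.1 M HCl wash
Reagents that add atoms: trimethyltin hydroxide, C[Sn](C)(C)O
Why: Non-basic methyl ester cleavage by hydroxide transfer from trimethyltin hydroxide, chosen over aqueous alkali so that the β-silyloxy ketone should not lose silanolate by E1cB elimination.

Step 8
Reactants: 13 (3S,13Z,16Z)-5-oxo-3-(prop-2-en-1-yl)-3-[(triethylsilyl)oxy]docosa-13,16-dienoic acid; 14 tributyl(ethenyl)stannane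
Product: 16 (5S,15Z,18Z)-5-(prop-2-en-1-yl)-5-[(triethylsilyl)oxy]tetracosa-1,15,18-triene-3,7-dione, via acid chloride 15 (not isolated)
Conditions: 1-chloro-N,N,2-trimethylprop-1-en-1-amine (Ghosez reagent), CH2Cl2, 0 °C → rt; then 14, PdCl2(PPh3)2 (3 mol %), BHT, THF, 50 °C
Reagents that add atoms: none
Why: The acid should be converted to its chloride under neutral conditions by the α-chloroenamine, and Stille acylation with the vinylstannane, a standard entry to vinyl ketones, should then leave the saturated ketone, silyl ether and alkenes alone.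

Step 9
Reactants: 16 (5S,15Z,18Z)-5-(prop-2-en-1-yl)-5-[(triethylsilyl)oxy]tetracosa-1,15,18-triene-3,7-dione
Product: 17 (5S)-5-[(10Z,13Z)-2-oxononadeca-10,13-dien-1-yl]-5-[(triethylsilyl)oxy]cyclohex-2-en-1-one
Conditions: second-generation Grubbs catalyst RuCl2(=CHPh)(H2IMes)(PCy3) (5 mol %), 1,4-benzoquinone (10 mol %), CH2Cl2 (5 mM), 40 °C, argon sparge, stopped as soon as 16 is consumed
Reagents that add atoms: none
Why: Olefin metathesis by the Chauvin mechanism: the ruthenium benzylidene should first exchange with the unhindered terminal alkene of the allyl arm, the new alkylidene then adds [2+2] across the vinyl ketone within the same molecule, and cycloreversion of the ruthenacyclobutane releases the enone, the chain being carried by a ruthenium methylidene with loss of ethene. The closest known reaction type is ring-closing metathesis of 1,7-dienes that pair an allyl carbinol with a vinyl ketone to give cyclohex-2-enones. The one ring formed is the six-membered carbocycle, closed at C2=C3 by joining the inner alkene carbons of an octa-1,7-dien-3-one unit, and the ring size forces the new alkene to be cis. No stereocentre is created; C5 lies two bonds from either reacting alkene and is carried through unchanged. The step needs chemoselectivity for the two monosubstituted alkenes over the two Z-1,2-disubstituted alkenes of the chain, which should follow from the much slower reaction of internal alkenes, from the entropic advantage of six-ring closure reinforced by the quaternary C5 (gem-disubstituent effect), and from high dilution, ethene removal and a short reaction time. The silyl ether keeps the C5 oxygen from adding to the vinyl ketone and from binding ruthenium.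

Step 10
Reactants: 17 (5S)-5-[(10Z,13Z)-2-oxononadeca-10,13-dien-1-yl]-5-[(triethylsilyl)oxy]cyclohex-2-en-1-one
Product: 18 (5S)-5-hydroxy-5-[(10Z,13Z)-2-oxononadeca-10,13-dien-1-yl]cyclohex-2-en-1-one (target)
Conditions: HF·pyridine, excess pyridine, THF, 0 °C
Reagents that add atoms: none
Why: Fluoride-mediated cleavage of the triethylsilyl ether under buffered, nearly neutral conditions should free the tertiary alcohol without retro-aldol cleavage or dehydration of the β-hydroxy enone toward the phenol, and no stereocentre is touched.

Compound list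

1 | dimethyl 3-oxopentanedioate | COC(=O)CC(=O)CC(=O)OC | starting material
2 | 3-bromoprop-1-ene (allyl bromide) | C=CCBr | starting material
3 | allylindium sesquibromide (diallylindium bromide · allylindium dibromide) | C=CC[In](Br)CC=C.C=CC[In](Br)Br | intermediate
4 | dimethyl 3-hydroxy-3-(prop-2-en-1-yl)pentanedioate | COC(=O)CC(O)(CC=C)CC(=O)OC | intermediate
5 | (3S)-3-hydroxy-3-(2-methoxy-2-oxoethyl)hex-5-enoic acid | OC(=O)C[C@@](O)(CC=C)CC(=O)OC | intermediate
6 | methyl (3R)-3-[2-(ethylsulfanyl)-2-oxoethyl]-3-hydroxyhex-5-enoate | CCSC(=O)C[C@@](O)(CC=C)CC(=O)OC | intermediate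
7 | methyl (3R)-3-[2-(ethylsulfanyl)-2-oxoethyl]-3-[(triethylsilyl)oxy]hex-5-enoate | CCSC(=O)C[C@@](O[Si](CC)(CC)CC)(CC=C)CC(=O)OC | intermediate
8 | linoleic acid, (9Z,12Z)-octadeca-9,12-dienoic acid | CCCCC/C=C\C/C=C\CCCCCCCC(=O)O | starting material
9 | Barton ester, 2-sulfanylidenepyridin-1(2H)-yl (9Z,12Z)-octadeca-9,12-dienoate | CCCCC/C=C\C/C=C\CCCCCCCC(=O)ON1C=CC=CC1=S | intermediate
10 | (8Z,11Z)-1-iodoheptadeca-8,11-diene | CCCCC/C=C\C/C=C\CCCCCCCI | intermediate
11 | [(8Z,11Z)-heptadeca-8,11-dien-1-yl]zinc iodide | CCCCC/C=C\C/C=C\CCCCCCC[Zn]I | intermediate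
12 | methyl (3S,13Z,16Z)-5-oxo-3-(prop-2-en-1-yl)-3-[(triethylsilyl)oxy]docosa-13,16-dienoate | CCCCC/C=C\C/C=C\CCCCCCCC(=O)C[C@@](O[Si](CC)(CC)CC)(CC=C)CC(=O)OC | intermediate
13 | (3S,13Z,16Z)-5-oxo-3-(prop-2-en-1-yl)-3-[(triethylsilyl)oxy]docosa-13,16-dienoic acid | CCCCC/C=C\C/C=C\CCCCCCCC(=O)C[C@@](O[Si](CC)(CC)CC)(CC=C)CC(=O)O | intermediate
14 | tributyl(ethenyl)stannane | CCCC[Sn](CCCC)(CCCC)C=C | starting material
15 | (3S,13Z,16Z)-5-oxo-3-(prop-2-en-1-yl)-3-[(triethylsilyl)oxy]docosa-13,16-dienoyl chloride | CCCCC/C=C\C/C=C\CCCCCCCC(=O)C[C@@](O[Si](CC)(CC)CC)(CC=C)CC(=O)Cl | intermediate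
16 | (5S,15Z,18Z)-5-(prop-2-en-1-yl)-5-[(triethylsilyl)oxy]tetracosa-1,15,18-triene-3,7-dione | CCCCC/C=C\C/C=C\CCCCCCCC(=O)C[C@@](O[Si](CC)(CC)CC)(CC=C)CC(=O)C=C | intermediate
17 | (5S)-5-[(10Z,13Z)-2-oxononadeca-10,13-dien-1-yl]-5-[(triethylsilyl)oxy]cyclohex-2-en-1-one | CCCCC/C=C\C/C=C\CCCCCCCC(=O)C[C@@]1(O[Si](CC)(CC)CC)CC=CC(=O)C1 | intermediate
18 | (5S)-5-hydroxy-5-[(10Z,13Z)-2-oxononadeca-10,13-dien-1-yl]cyclohex-2-en-1-one | CCCCC/C=C\C/C=C\CCCCCCCC(=O)C[C@@]1(O)CC=CC(=O)C1 | target

Total step count: 10 (steps 1–10).
Longest linear sequence: 9 steps (steps 1–4 and 6–10, from dimethyl 3-oxopentanedioate); step 5 is a one-step side branch that joins at step 6.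

Steps most likely to fail

Step 2, esterase desymmetrisation. The enzyme may discriminate the two enantiotopic ester arms poorly, or in the opposite sense, because the allyl group is larger than the methyl group of the model substrate. The result would be a half-ester of low enantiomeric purity. The fallback sets out from 4. Saponification with LiOH in aqueous THF would give 3-hydroxy-3-(prop-2-en-1-yl)pentanedioic acid F1. Dehydration with DCC would close it to 4-hydroxy-4-(prop-2-en-1-yl)oxane-2,6-dione F2. Methanolysis of this prochiral anhydride in toluene at low temperature, mediated by quinidine or quinine (whichever member of the pseudoenantiomeric pair favours the S acid), would return to 5. The acid can then be enriched further by crystallising an amine salt.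

Step 8, acyl chloride formation and Stille acylation. The activated acyl group may be captured by the δ-ketone within the molecule (enol lactone or cyclic pseudo-chloride formation). The silyl ether may be cleaved by adventitious HCl. The vinyl ketone may also polymerise or suffer conjugate addition under the coupling conditions. The fallback sets out from 13. Carbodiimide coupling with benzenethiol (EDC·HCl, DMAP, CH2Cl2) would give S-phenyl (3S,13Z,16Z)-5-oxo-3-(prop-2-en-1-yl)-3-[(triethylsilyl)oxy]docosa-13,16-dienethioate F3, a stable acyl donor that cannot cyclise onto the ketone. Its coupling with 14 under neutral conditions (Pd2(dba)3, tri(2-furyl)phosphine, copper diphenylphosphinate CuO2PPh2 with monovalent copper, THF, rt) would come back to the route at 16.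

Step 9, ring-closing metathesis. Turnover at the electron-poor vinyl ketone may be slow enough for the catalyst to engage the chain Z-alkenes (ethenolysis, chain truncation, Z/E scrambling) or to decay to ruthenium hydrides that migrate double bonds. The fallback sets out from 16. Luche reduction (NaBH4, CeCl3·7H2O, MeOH, −78 → 0 °C) would give (5S,15Z,18Z)-5-(prop-2-en-1-yl)-5-[(triethylsilyl)oxy]tetracosa-1,15,18-triene-3,7-diol F4 as a mixture of carbinol epimers. Its allyl and allylic alcohol arms should close readily with the less active first-generation Grubbs catalyst RuCl2(=CHPh)(PCy3)2, which discriminates more strongly against internal alkenes, to give (5S)-5-[(10Z,13Z)-2-hydroxynonadeca-10,13-dien-1-yl]-5-[(triethylsilyl)oxy]cyclohex-2-en-1-ol F5. Oxidation of both secondary alcohols with Dess–Martin periodinane (NaHCO3, CH2Cl2) would return to the route at 17.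

Further compounds

F1 | step 2 | 3-hydroxy-3-(prop-2-en-1-yl)pentanedioic acid | OC(=O)CC(O)(CC=C)CC(=O)O
F2 | step 2 | 4-hydroxy-4-(prop-2-en-1-yl)oxane-2,6-dione | O=C1CC(O)(CC=C)CC(=O)O1
F3 | step 8 | S-phenyl (3S,13Z,16Z)-5-oxo-3-(prop-2-en-1-yl)-3-[(triethylsilyl)oxy]docosa-13,16-dienethioate | CCCCC/C=C\C/C=C\CCCCCCCC(=O)C[C@@](O[Si](CC)(CC)CC)(CC=C)CC(=O)Sc1ccccc1
F4 | step 9 | (5S,15Z,18Z)-5-(prop-2-en-1-yl)-5-[(triethylsilyl)oxy]tetracosa-1,15,18-triene-3,7-diol, epimer mixture at C3 and C7 | CCCCC/C=C\C/C=C\CCCCCCCC(O)C[C@@](O[Si](CC)(CC)CC)(CC=C)CC(O)C=C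
F5 | step 9 | (5S)-5-[(10Z,13Z)-2-hydroxynonadeca-10,13-dien-1-yl]-5-[(triethylsilyl)oxy]cyclohex-2-en-1-ol, epimer mixture at C1 and C2' | CCCCC/C=C\C/C=C\CCCCCCCC(O)C[C@@]1(O[Si](CC)(CC)CC)CC=CC(O)C1
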